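The target is the ester of a 15-oxo-labda-8(17),12-dien-16-oic acid with a 14-hydroxy-labda-8(17),12-dien-16,15-olide (labdane numbering). Both halves are made from one aldehyde, γ-bicyclohomofarnesal, and joined at the end by esterification. The aldehyde rests on a catalytic asymmetric, inverse-demand intramolecular Diels–Alder reaction. Ring B (C5–C10) is read as a cyclohexene in which the C5=C6 vinyl group has added across a C7=C8–C9=C10 diene, whose formyl group becomes the exocyclic methylene carbon C17. One operation closes rings A and B, forms C6–C7 and C5–C10, and sets C5 and C10. The precursor is an acyclic 2-formyl triene with a geometrically defined tetrasubstituted C9=C10 bond.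

Key step: step 10

Remark: labdane numbering is used throughout (primed for the lactone half); the enantiomer of the oxazaborolidine that gives (4aS,8aS)-12 is used in step 10.

Step 1
Reactants: 1 methyl 3,3-dimethylpent-4-enoate
Product: 2 3,3-dimethylpent-4-en-1-ol
Conditions: LiAlH4, Et2O, 0 °C; aqueous work-up
Reagents that add atoms: none
Why: Hydride reduction of the ester to the primary alcohol, the isolated vinyl group being inert to LiAlH4.

Step 2
Reactants: 2 3,3-dimethylpent-4-en-1-ol
Product: 3 5-iodo-3,3-dimethylpent-1-ene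
Conditions: I2, PPh3, imidazole, CH2Cl2, 0 °C to rt
Reagents that add atoms: iodine, II
Why: Appel-type iodination, an SN2 displacement of the alkoxyphosphonium ion at an unhindered primary carbon.

Step 3
Reactants: 4 2-acetylbutyrolactone (3-acetyldihydrofuran-2(3H)-one); 3 5-iodo-3,3-dimethylpent-1-ene
Product: 5 3-(5,5-dimethylhept-6-enoyl)dihydrofuran-2(3H)-one
Conditions: LiN(i-Pr)2 (2.2 equiv), THF, −78 to 0 °C; then 3, DMPU, 0 °C to rt; aqueous quench
Reagents that add atoms: none
Why: The β-keto lactone dianion is alkylated at its more basic terminal (former methyl) carbon, as in the dianion alkylation of acetoacetates, which joins C1 to C2.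

Step 4
Reactants: 5 3-(5,5-dimethylhept-6-enoyl)dihydrofuran-2(3H)-one
Product: 6 (Z)-5,5-dimethyl-1-(2-oxodihydrofuran-3(2H)-ylidene)hept-6-en-1-yl trifluoromethanesulfonate
Conditions: NaH, Et2O, 0 °C; then Tf2O, −78 to 0 °C
Reagents that add atoms: trifluoromethanesulfonic anhydride, O=S(=O)(OS(=O)(=O)C(F)(F)F)C(F)(F)F
Why: O-sulfonylation of the sodium-chelated enolate, whose enolate oxygen is held cis to the lactone carbonyl, should give the (Z)-enol triflate and so fixes the geometry of the future C9=C10 bond.

Step 5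
Reactants: 6 (Z)-enol triflate
Product: 7 (E)-3-(6,6-dimethyloct-7-en-2-ylidene)dihydrofuran-2(3H)-one
Conditions: Me2CuLi, THF, −78 to −20 °C
Reagents that add atoms: lithium dimethylcuprate, [Li+].C[Cu-]C
Why: Cuprate addition–elimination on the β-triflyloxy enoate replaces triflate by methyl with retention, so the methyl group ends cis to the carbonyl carbon C8 and the chain cis to C11 (the descriptor changes to E only through the priority rules).

Step 6
Reactants: 7 (E)-3-(6,6-dimethyloct-7-en-2-ylidene)dihydrofuran-2(3H)-one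
Product: 8 (E)-3-(2-hydroxyethyl)-4,8,8-trimethyldeca-3,9-dien-2-one (in equilibrium with its cyclic lactol)
Conditions: MeLi (1.05 equiv), THF, −78 °C; then aq. NH4Cl
Reagents that add atoms: methyllithium, [Li]C
Why: 1,2-Addition of one methyllithium to the lactone carbonyl gives a lithium hemiketal alkoxide that persists at −78 °C, so the methyl ketone (C7–C8) is released only on work-up and is not attacked twice.

Step 7
Reactants: 8 (E)-3-(2-hydroxyethyl)-4,8,8-trimethyldeca-3,9-dien-2-one
Product: 9 (E)-3-[2-(tert-butyldimethylsilyloxy)ethyl]-4,8,8-trimethyldeca-3,9-dien-2-one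
Conditions: TBSCl, imidazole, DMF, rt
Reagents that add atoms: tert-butyldimethylsilyl chloride, CC(C)(C)[Si](C)(C)Cl
Why: Silylation of the primary hydroxyl group of the open-chain tautomer drains the lactol equilibrium and frees the methyl ketone.

Step 8
Reactants: 9 (E)-3-[2-(tert-butyldimethylsilyloxy)ethyl]-4,8,8-trimethyldeca-3,9-dien-2-one
Product: 10 (E)-3-[2-(tert-butyldimethylsilyloxy)ethyl]-4,8,8-trimethyldeca-1,3,9-trien-2-yl trifluoromethanesulfonate
Conditions: KN(SiMe3)2, THF, −78 °C; then PhNTf2, −78 to 0 °C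
Reagents that add atoms: N-phenylbis(trifluoromethanesulfonimide), O=S(=O)(N(c1ccccc1)S(=O)(=O)C(F)(F)F)C(F)(F)F
Why: Kinetic deprotonation of the methyl ketone at its methyl group gives the cross-conjugated enolate, and its O-triflation delivers the 2-triflyloxy-1,3-diene (C7=C8).

Step 9
Reactants: 10 dienyl triflate
Product: 11 (E)-3-[2-(tert-butyldimethylsilyloxy)ethyl]-4,8,8-trimethyl-2-methylidenedeca-3,9-dienal
Conditions: Pd(OAc)2 (5 mol %), 1,3-bis(diphenylphosphino)propane, CO (1 atm), Et3SiH (slow addition), Et3N, DMF, 60 °C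
Reagents that add atoms: carbon monoxide, [C-]#[O+]
Why: Palladium-catalysed reductive carbonylation of an enol triflate (oxidative addition, CO insertion, hydride transfer from the silane to the acylpalladium species) puts the formyl carbon C17 on C8.

Step 10
Reactants: 11 (E)-3-[2-(tert-butyldimethylsilyloxy)ethyl]-4,8,8-trimethyl-2-methylidenedeca-3,9-dienal
Product: 12 (4aS,8aS)-1-[2-(tert-butyldimethylsilyloxy)ethyl]-5,5,8a-trimethyl-3,4,4a,5,6,7,8,8a-octahydronaphthalene-2-carbaldehyde
Conditions: the appropriate enantiomer of 3,3-diphenyl-1-(2-methylphenyl)tetrahydro-1H,3H-pyrrolo[1,2-c][1,3,2]oxazaborole (20 mol %), Tf2NH (20 mol %), CH2Cl2, −78 to −20 °C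
Reagents that add atoms: none
Why: Proposed new method: the protonated oxazaborolidine binds the formyl group of 11 and lowers the LUMO of the 2-formyl diene, so that the unactivated vinyl group should add in a concerted but strongly asynchronous inverse-electron-demand intramolecular Diels–Alder reaction in which the unhindered C6–C7 bond (nucleophilic vinyl terminus to the formyl-activated methylidene carbon) leads and the congested C5–C10 bond follows; the closest known reaction types are the oxazaborolidinium-catalysed Diels–Alder reaction of 2-substituted acroleins and the inverse-demand cycloadditions of 2-acyl and 2-alkoxycarbonyl dienes with simple alkenes. Ring B closes as the [4+2] ring (C5–C6 onto C7–C8–C9–C10) and ring A closes in the same event through the C5–C10 bond, the four-carbon tether C1–C4 lying as a chair between the diene terminus C10 and the dienophile carbon C5. The stereocentres C5 and C10 are created together: their trans relation (C10 methyl anti to H5) comes from the anti transition state, in which C6 and C9 are both equatorial on the forming ring A, whereas either syn transition state must place C9 with its silyloxyethyl arm or C6 axial on that chair. Their absolute configuration is set by the catalyst, which covers one face of the coplanar formyl–diene unit. The step needs regio-, trans- and enantioselectivity: the tether enforces the regiochemistry, the E geometry of the C9=C10 bond made in steps 4 and 5 puts the tether outside and the methyl group inside on the diene terminus so that the anti chair is open, and the catalyst enantiomer is chosen for the required face. The silyl ether and the alkenes should tolerate the low-temperature Lewis acid conditions.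

Step 11
Reactants: 12 (4aS,8aS)-octahydronaphthalene-2-carbaldehyde
Product: 15 tert-butyldimethyl{2-[(1S,4aS,8aS)-5,5,8a-trimethyl-2-methylidenedecahydronaphthalen-1-yl]ethoxy}silane, via tosylhydrazone 13 (not isolated), via allylic diazene 14 (not isolated)
Conditions: TsNHNH2, THF, rt, then evaporation; catecholborane, CHCl3, 0 °C; then NaOAc·3H2O, reflux
Reagents that add atoms: none
Why: Reduction of the α,β-unsaturated tosylhydrazone with catecholborane and loss of sulfinate gives an allylic diazene, whose retro-ene loss of N2 moves the double bond to the exocyclic C8=C17 position and delivers hydrogen to C9 from the α-face, anti to the axial C10 methyl group, which sets C9 with its side chain equatorial.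

Step 12
Reactants: 15 silyl ether
Product: 16 2-[(1S,4aS,8aS)-5,5,8a-trimethyl-2-methylidenedecahydronaphthalen-1-yl]ethanol (γ-bicyclohomofarnesol)
Conditions: Bu4NF, THF, rt
Reagents that add atoms: none
Why: Fluoride cleavage of the primary silyl ether, to which nothing else in the molecule responds.

Step 13
Reactants: 16 γ-bicyclohomofarnesol
Product: 17 2-[(1S,4aS,8aS)-5,5,8a-trimethyl-2-methylidenedecahydronaphthalen-1-yl]acetaldehyde (γ-bicyclohomofarnesal)
Conditions: Dess–Martin periodinane, NaHCO3, CH2Cl2, 0 °C to rt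
Reagents that add atoms: none
Why: Buffered Dess–Martin oxidation of the primary alcohol stops at the aldehyde and leaves the exocyclic alkene and the C9 stereocentre (not α to the carbonyl) untouched.

Step 14
Reactants: 18 [2-(1,3-dioxolan-2-yl)ethyl]triphenylphosphonium bromide
Product: 21 methyl 3-(1,3-dioxolan-2-yl)-2-(triphenyl-λ5-phosphanylidene)propanoate, via phosphonium ylide 19 (not isolated), via acylphosphonium chloride 20 (not isolated)
Conditions: NaN(SiMe3)2 (1.0 equiv), THF, −78 °C; ClCO2Me (1.0 equiv); then NaN(SiMe3)2 (1.0 equiv), −78 °C to rt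
Reagents that add atoms: methyl chloroformate, COC(=O)Cl
Why: C-acylation of a non-stabilised phosphonium ylide with a chloroformate, followed by deprotonation of the acylphosphonium salt, is the standard entry to α-substituted ester-stabilised ylides.

Step 15
Reactants: 17 γ-bicyclohomofarnesal; 21 stabilised ylide
Product: 22 methyl (E)-2-(1,3-dioxolan-2-ylmethyl)-4-[(1S,4aS,8aS)-5,5,8a-trimethyl-2-methylidenedecahydronaphthalen-1-yl]but-2-enoate
Conditions: toluene, 80 °C
Reagents that add atoms: none
Why: The Wittig reaction of an ester-stabilised α-substituted ylide with an aliphatic aldehyde is steered to the (E)-enoate, placing C11 trans to the ester carbon C16.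

Step 16
Reactants: 22 methyl ester
Product: 23 (E)-2-(1,3-dioxolan-2-ylmethyl)-4-[(1S,4aS,8aS)-5,5,8a-trimethyl-2-methylidenedecahydronaphthalen-1-yl]but-2-enoic acid
Conditions: LiOH, THF/MeOH/H2O, 40 °C; then 1 M HCl to pH 4, 0 °C
Reagents that add atoms: lithium hydroxide, [Li+].[OH-]
Why: Saponification of the methyl ester, the dioxolane being stable to base and to the brief cold acidification.

Step 17
Reactants: 24 (R)-4-hydroxydihydrofuran-2(3H)-one
Product: 25 (R)-4-(tert-butyldimethylsilyloxy)dihydrofuran-2(3H)-one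
Conditions: TBSCl, imidazole, DMF, rt
Reagents that add atoms: tert-butyldimethylsilyl chloride, CC(C)(C)[Si](C)(C)Cl
Why: Silylation of the secondary alcohol, in which the stereocentre (the future C14') takes no part.

Step 18
Reactants: 25 silyloxy lactone; 17 γ-bicyclohomofarnesal
Product: 26 (3R,4R)-4-(tert-butyldimethylsilyloxy)-3-{1-hydroxy-2-[(1S,4aS,8aS)-5,5,8a-trimethyl-2-methylidenedecahydronaphthalen-1-yl]ethyl}dihydrofuran-2(3H)-one (mixture at the carbinol carbon)
Conditions: LiN(SiMe3)2, THF, −78 °C; then 17, −78 °C; aq. NH4Cl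
Reagents that add atoms: none
Why: Aldol addition of the lactone lithium enolate, attacked anti to the β-silyloxy group (3,4-trans); the carbinol centre forms as a mixture, and both new centres are erased in step 19.

Step 19
Reactants: 26 aldol adduct
Product: 28 (3E,4R)-4-(tert-butyldimethylsilyloxy)-3-{2-[(1S,4aS,8aS)-5,5,8a-trimethyl-2-methylidenedecahydronaphthalen-1-yl]ethylidene}dihydrofuran-2(3H)-one, via mesylate 27 (not isolated)
Conditions: MsCl, Et3N, CH2Cl2, 0 °C; then DBU, 0 °C to rt
Reagents that add atoms: none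
Why: E1cB elimination of the side-chain mesylate, a far better leaving group than the ring silyloxy group, gives the exocyclic C12'=C13' alkene, the (E) isomer (chain anti to the lactone carbonyl) being the favoured one.

Step 20
Reactants: 28 silyl-protected alkylidene lactone
Product: 29 (3E,4R)-4-hydroxy-3-{2-[(1S,4aS,8aS)-5,5,8a-trimethyl-2-methylidenedecahydronaphthalen-1-yl]ethylidene}dihydrofuran-2(3H)-one
Conditions: HF·pyridine, THF, 0 °C to rt
Reagents that add atoms: none
Why: Acidic fluoride desilylation avoids the basic conditions under which the β-hydroxy-α-alkylidene lactone could eliminate, and leaves C14' untouched.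

Step 21
Reactants: 23 acid; 29 hydroxy lactone
Product: 30 (3R,4E)-5-oxo-4-{2-[(1S,4aS,8aS)-5,5,8a-trimethyl-2-methylidenedecahydronaphthalen-1-yl]ethylidene}tetrahydrofuran-3-yl (E)-2-(1,3-dioxolan-2-ylmethyl)-4-[(1S,4aS,8aS)-5,5,8a-trimethyl-2-methylidenedecahydronaphthalen-1-yl]but-2-enoate
Conditions: EDC·HCl, DMAP (0.2 equiv), CH2Cl2, 0 °C to rt
Reagents that add atoms: none
Why: Carbodiimide (Steglich) esterification acylates the secondary alcohol with retention at C14', and the (E)-enoic acid has no tendency to isomerise.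

Step 22
Reactants: 30 dioxolane-protected ester
Product: 31 (3R,4E)-5-oxo-4-{2-[(1S,4aS,8aS)-5,5,8a-trimethyl-2-methylidenedecahydronaphthalen-1-yl]ethylidene}tetrahydrofuran-3-yl (E)-2-(2-oxoethyl)-4-[(1S,4aS,8aS)-5,5,8a-trimethyl-2-methylidenedecahydronaphthalen-1-yl]but-2-enoate (CNP0274315.1)
Conditions: pyridinium p-toluenesulfonate, acetone/H2O (9:1), 50 °C
Reagents that add atoms: water, O
Why: Mild acid-catalysed hydrolysis of the dioxolane should release the C15 aldehyde without touching the esters or the exocyclic alkenes.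

Compound list
1 | methyl 3,3-dimethylpent-4-enoate | COC(=O)CC(C)(C)C=C | starting material
2 | 3,3-dimethylpent-4-en-1-ol | OCCC(C)(C)C=C | intermediate
3 | 5-iodo-3,3-dimethylpent-1-ene | ICCC(C)(C)C=C | intermediate
4 | 2-acetylbutyrolactone (3-acetyldihydrofuran-2(3H)-one) | CC(=O)C1CCOC1=O | starting material
5 | 3-(5,5-dimethylhept-6-enoyl)dihydrofuran-2(3H)-one | C=CC(C)(C)CCCC(=O)C1CCOC1=O | intermediate
6 | (Z)-5,5-dimethyl-1-(2-oxodihydrofuran-3(2H)-ylidene)hept-6-en-1-yl trifluoromethanesulfonate | O=C1OCC/C1=C(/OS(=O)(=O)C(F)(F)F)CCCC(C)(C)C=C | intermediate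
7 | (E)-3-(6,6-dimethyloct-7-en-2-ylidene)dihydrofuran-2(3H)-one | O=C1OCC/C1=C(/C)CCCC(C)(C)C=C | intermediate
8 | (E)-3-(2-hydroxyethyl)-4,8,8-trimethyldeca-3,9-dien-2-one | CC(=O)/C(CCO)=C(\C)CCCC(C)(C)C=C | intermediate
9 | (E)-3-[2-(tert-butyldimethylsilyloxy)ethyl]-4,8,8-trimethyldeca-3,9-dien-2-one | CC(=O)/C(CCO[Si](C)(C)C(C)(C)C)=C(\C)CCCC(C)(C)C=C | intermediate
10 | (E)-3-[2-(tert-butyldimethylsilyloxy)ethyl]-4,8,8-trimethyldeca-1,3,9-trien-2-yl trifluoromethanesulfonate | C=C(OS(=O)(=O)C(F)(F)F)/C(CCO[Si](C)(C)C(C)(C)C)=C(\C)CCCC(C)(C)C=C | intermediate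
11 | (E)-3-[2-(tert-butyldimethylsilyloxy)ethyl]-4,8,8-trimethyl-2-methylidenedeca-3,9-dienal | C=C(C=O)/C(CCO[Si](C)(C)C(C)(C)C)=C(\C)CCCC(C)(C)C=C | intermediate
12 | (4aS,8aS)-1-[2-(tert-butyldimethylsilyloxy)ethyl]-5,5,8a-trimethyl-3,4,4a,5,6,7,8,8a-octahydronaphthalene-2-carbaldehyde | O=CC=1CC[C@H]2C(C)(C)CCC[C@]2(C)C=1CCO[Si](C)(C)C(C)(C)C | intermediate
13 | N-tosylhydrazone of 12 | Cc1ccc(cc1)S(=O)(=O)N/N=C/C=1CC[C@H]2C(C)(C)CCC[C@]2(C)C=1CCO[Si](C)(C)C(C)(C)C | intermediate (not isolated)
14 | allylic diazene from 13 | N=NCC=1CC[C@H]2C(C)(C)CCC[C@]2(C)C=1CCO[Si](C)(C)C(C)(C)C | intermediate (not isolated)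
15 | tert-butyldimethyl{2-[(1S,4aS,8aS)-5,5,8a-trimethyl-2-methylidenedecahydronaphthalen-1-yl]ethoxy}silane | C=C1CC[C@H]2C(C)(C)CCC[C@]2(C)[C@H]1CCO[Si](C)(C)C(C)(C)C | intermediate
16 | 2-[(1S,4aS,8aS)-5,5,8a-trimethyl-2-methylidenedecahydronaphthalen-1-yl]ethanol (γ-bicyclohomofarnesol) | C=C1CC[C@H]2C(C)(C)CCC[C@]2(C)[C@H]1CCO | intermediate
17 | 2-[(1S,4aS,8aS)-5,5,8a-trimethyl-2-methylidenedecahydronaphthalen-1-yl]acetaldehyde (γ-bicyclohomofarnesal) | C=C1CC[C@H]2C(C)(C)CCC[C@]2(C)[C@H]1CC=O | intermediate
18 | [2-(1,3-dioxolan-2-yl)ethyl]triphenylphosphonium bromide | [Br-].C1COC(CC[P+](c2ccccc2)(c2ccccc2)c2ccccc2)O1 | starting material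
19 | [2-(1,3-dioxolan-2-yl)ethylidene]triphenylphosphorane | C1COC(CC=P(c2ccccc2)(c2ccccc2)c2ccccc2)O1 | intermediate (not isolated)
20 | [3-(1,3-dioxolan-2-yl)-1-methoxy-1-oxopropan-2-yl]triphenylphosphonium chloride | [Cl-].COC(=O)C(CC1OCCO1)[P+](c1ccccc1)(c1ccccc1)c1ccccc1 | intermediate (not isolated)
21 | methyl 3-(1,3-dioxolan-2-yl)-2-(triphenyl-λ5-phosphanylidene)propanoate | COC(=O)C(CC1OCCO1)=P(c1ccccc1)(c1ccccc1)c1ccccc1 | intermediate
22 | methyl (E)-2-(1,3-dioxolan-2-ylmethyl)-4-[(1S,4aS,8aS)-5,5,8a-trimethyl-2-methylidenedecahydronaphthalen-1-yl]but-2-enoate | C=C1CC[C@H]2C(C)(C)CCC[C@]2(C)[C@H]1C/C=C(\CC1OCCO1)C(=O)OC | intermediate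
23 | (E)-2-(1,3-dioxolan-2-ylmethyl)-4-[(1S,4aS,8aS)-5,5,8a-trimethyl-2-methylidenedecahydronaphthalen-1-yl]but-2-enoic acid | C=C1CC[C@H]2C(C)(C)CCC[C@]2(C)[C@H]1C/C=C(\CC1OCCO1)C(=O)O | intermediate
24 | (R)-4-hydroxydihydrofuran-2(3H)-one | O[C@H]1COC(=O)C1 | starting material
25 | (R)-4-(tert-butyldimethylsilyloxy)dihydrofuran-2(3H)-one | CC(C)(C)[Si](C)(C)O[C@H]1COC(=O)C1 | intermediate
26 | (3R,4R)-4-(tert-butyldimethylsilyloxy)-3-{1-hydroxy-2-[(1S,4aS,8aS)-5,5,8a-trimethyl-2-methylidenedecahydronaphthalen-1-yl]ethyl}dihydrofuran-2(3H)-one | CC(C)(C)[Si](C)(C)O[C@H]1COC(=O)[C@@H]1C(O)C[C@H]1C(=C)CC[C@H]2C(C)(C)CCC[C@]12C | intermediate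
27 | methanesulfonate of 26 (3,4-trans) | CC(C)(C)[Si](C)(C)O[C@H]1COC(=O)[C@@H]1C(OS(C)(=O)=O)C[C@H]1C(=C)CC[C@H]2C(C)(C)CCC[C@]12C | intermediate (not isolated)
28 | (3E,4R)-4-(tert-butyldimethylsilyloxy)-3-{2-[(1S,4aS,8aS)-5,5,8a-trimethyl-2-methylidenedecahydronaphthalen-1-yl]ethylidene}dihydrofuran-2(3H)-one | CC(C)(C)[Si](C)(C)O[C@H]1COC(=O)/C1=C/C[C@H]1C(=C)CC[C@H]2C(C)(C)CCC[C@]12C | intermediate
29 | (3E,4R)-4-hydroxy-3-{2-[(1S,4aS,8aS)-5,5,8a-trimethyl-2-methylidenedecahydronaphthalen-1-yl]ethylidene}dihydrofuran-2(3H)-one | O[C@H]1COC(=O)/C1=C/C[C@H]1C(=C)CC[C@H]2C(C)(C)CCC[C@]12C | intermediate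
30 | dioxolane-protected ester of 23 with 29 | C=C1CC[C@H]2C(C)(C)CCC[C@]2(C)[C@H]1C/C=C(\CC1OCCO1)C(=O)O[C@H]1COC(=O)/C1=C/C[C@H]1C(=C)CC[C@H]2C(C)(C)CCC[C@]12C | intermediate
31 | CNP0274315.1 | C=C1CC[C@H]2C(C)(C)CCC[C@]2(C)[C@H]1C/C=C(\CC=O)C(=O)O[C@H]1COC(=O)/C1=C/C[C@H]1C(=C)CC[C@H]2C(C)(C)CCC[C@]12C | target

Total step count: 22. Longest linear sequence: 18 steps (steps 1–13 and 18–22).

Steps most likely to fail

Step 10 (the step that bears the label "Proposed new method:"). The cycloaddition may lose enantiofacial discrimination, may close through a syn transition state to the cis-fused ring system, or may leave the concerted path for a stepwise cationic one with a 1,2-methyl shift next to C5. The fallback uses known chemistry and sets out from 11. The triene is cyclised without a chiral catalyst as a plain inverse-demand intramolecular Diels–Alder reaction (toluene, BHT, 140 °C, sealed tube; or Me2AlCl, CH2Cl2, −40 °C). This should give the racemic trans-fused aldehyde, that is 12 together with its mirror image, the (4aR,8aR)-aldehyde F1. The two are separated by preparative chromatography on a chiral stationary phase, and the route is re-entered at 12.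

Step 9. The vinylpalladium species may be reduced before it takes up CO (hydrodetriflation), or the sensitive 2-formyl diene may be lost by dimerisation during the reaction. The fallback sets out from 10. Palladium-catalysed methoxycarbonylation (Pd(OAc)2, 1,3-bis(diphenylphosphino)propane, CO, MeOH, Et3N, DMF) gives the stable methyl dienoate F2. Reduction with i-Bu2AlH at −78 °C gives the dienyl alcohol F3. Oxidation of this allylic alcohol with MnO2 just before use returns to 11.

Step 18. The β-silyloxy group may be eliminated from the lithium enolate of 25 (giving a butenolide) before the enolate meets the aldehyde. The fallback sets out from 25. The enolate is trapped as it forms (LiN(i-Pr)2 with Me3SiCl already present, THF, −100 °C) as the silyl ketene acetal F4. This is joined to 17 in a BF3·OEt2-mediated Mukaiyama aldol addition at −78 °C, which returns to 26.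

Further compounds
F1 | step 10 | (4aR,8aR)-1-[2-(tert-butyldimethylsilyloxy)ethyl]-5,5,8a-trimethyl-3,4,4a,5,6,7,8,8a-octahydronaphthalene-2-carbaldehyde (mirror image of 12) | O=CC=1CC[C@@H]2C(C)(C)CCC[C@@]2(C)C=1CCO[Si](C)(C)C(C)(C)C
F2 | step 9 | methyl (E)-3-[2-(tert-butyldimethylsilyloxy)ethyl]-4,8,8-trimethyl-2-methylidenedeca-3,9-dienoate | C=C(C(=O)OC)/C(CCO[Si](C)(C)C(C)(C)C)=C(\C)CCCC(C)(C)C=C
F3 | step 9 | (E)-3-[2-(tert-butyldimethylsilyloxy)ethyl]-4,8,8-trimethyl-2-methylidenedeca-3,9-dien-1-ol | C=C(CO)/C(CCO[Si](C)(C)C(C)(C)C)=C(\C)CCCC(C)(C)C=C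
F4 | step 18 | (R)-tert-butyldimethyl{[5-(trimethylsilyloxy)-2,3-dihydrofuran-3-yl]oxy}silane | CC(C)(C)[Si](C)(C)O[C@H]1COC(O[Si](C)(C)C)=C1
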